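**Plan** (labdane numbering throughout)
- Cuts: O15–H from a silyl ether. C6–OAc comes from a C6 ketone, and that from a C5=C6 enol silane. The side chain is cut at C12–C13 (B-alkyl Suzuki–Miyaura) and C11=C12 (Wittig). Ring B is cut at C7–C8 and C9–C10 together (Diels–Alder), then C6–C7 (Grignard).
- Enabling feature: in ring B (C5–C10) the tetrasubstituted C8=C9 alkene lies 1,4 to the C5–C6 bond, and C6 carries oxygen. At the enol level of a C6 ketone, ring B is therefore a 1,4-cyclohexadiene, the adduct of an alkyne C8≡C9 and the diene C10=C5–C6=C7 on ring A. H7 and the C20 methyl are cis, as suprafacial addition to a (Z)-7-acetoxy diene requires.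
- Forward: ring A is bought (β-cyclocitral = C1–C6, C10, C18–C20) and C7 enters with its oxygen. Ring B closes in step 6 with 2-butynal (C8, C9, C11, C17). C12 (Wittig) and C13–C16 (alkenyl iodide) complete the chain.
- Helpers: the formyl group activates the alkyne and then becomes C11. The 6-silyloxy group steers regiochemistry, stores the C6 ketone and leaves in step 11. TBDPS keeps O15 apart from the two acetates.
- Stereochemistry: C10 from the chiral boron catalyst, C7 from the diene geometry (relative to C10), C5 by α-protonation, C6 by α-hydride attack, C13=C14 from syn-hydrozirconation.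

Key step: step 6

Assumption: the enantiomer of the oxazaborolidinium salt is taken to be the one that delivers the (7S,10S)-adduct.

Step 1
Reactants: 1 β-cyclocitral (2,6,6-trimethylcyclohex-1-ene-1-carbaldehyde)
Product: 3 1-(2,6,6-trimethylcyclohex-1-en-1-yl)ethane-1,2-diol (racemic), via β-hydroxysilane 2 (not isolated)
Conditions: ClCH2SiMe2(OiPr), Mg, THF; then 1, 0 °C; aq NH4Cl; crude 2: 30 % H2O2, KF, KHCO3, THF/MeOH, rt
Reagents that add atoms: (chloromethyl)(isopropoxy)dimethylsilane, ClC[Si](C)(C)OC(C)C; hydrogen peroxide, OO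
Why: Grignard 1,2-addition of a hydroxymethyl anion equivalent to the hindered enal followed by Tamao–Fleming oxidation of the C–Si bond brings in C7 already oxygenated, and the racemic carbinol centre is erased in step 3.

Step 2
Reactants: 3 1-(2,6,6-trimethylcyclohex-1-en-1-yl)ethane-1,2-diol
Product: 4 2-hydroxy-2-(2,6,6-trimethylcyclohex-1-en-1-yl)ethyl acetate (racemic)
Conditions: AcCl, 2,4,6-collidine, CH2Cl2, −78 °C
Reagents that add atoms: acetyl chloride, CC(=O)Cl
Why: Selective acylation of the primary hydroxyl, which reacts much faster than the secondary allylic one shielded by the trimethylcyclohexenyl group, puts the acetate that the target keeps at O7 in place.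

Step 3
Reactants: 4 2-hydroxy-2-(2,6,6-trimethylcyclohex-1-en-1-yl)ethyl acetate
Product: 5 2-oxo-2-(2,6,6-trimethylcyclohex-1-en-1-yl)ethyl acetate
Conditions: IBX (2-iodoxybenzoic acid), EtOAc, 80 °C
Reagents that add atoms: none
Why: IBX oxidation of the secondary allylic alcohol runs under neutral conditions, spares acetate and tetrasubstituted alkene, and erases the only (racemic) stereocentre.

Step 4
Reactants: 5 2-oxo-2-(2,6,6-trimethylcyclohex-1-en-1-yl)ethyl acetate
Product: 6 (Z)-2-(tert-butyldimethylsilyloxy)-2-(2,6,6-trimethylcyclohex-1-en-1-yl)ethenyl acetate (diene C10=C5–C6(OTBS)=C7H–OAc, O6 and O7 cis)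
Conditions: TBSOTf, Et3N, CH2Cl2, 0 °C → rt
Reagents that add atoms: tert-butyldimethylsilyl triflate, CC(C)(C)[Si](C)(C)OS(=O)(=O)C(F)(F)F
Why: Soft enolisation with silyl triflate and amine can only use the acidified C7 protons (C5 bears none and the twisted enone resists γ-deprotonation), and the bulk of ring A forces the acetoxy group trans to it, which is the (Z)-enol silane with O7 on the outside of the s-cis diene.

Step 5
Reactants: 7 but-2-yn-1-ol
Product: 8 but-2-ynal
Conditions: MnO2, CH2Cl2, rt; filtered, dried, used as solution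
Reagents that add atoms: none
Why: MnO2 oxidation of a propargylic alcohol stops cleanly at the volatile ynal, which is filtered, dried and used as its CH2Cl2 solution.

Step 6
Reactants: 6 (Z)-acetoxy(silyloxy)diene; 8 but-2-ynal
Product: 9 (7S,10S)-7α-acetoxy-6-(tert-butyldimethylsilyloxy)-12,13,14,15,16-pentanorlabda-5,8-dien-11-al (C5=C6 enol silane, C8 methyl, C9 formyl, C10 methyl β)
Conditions: 3,3-diphenyl-1-(2-methylphenyl)tetrahydro-1H,3H-pyrrolo[1,2-c][1,3,2]oxazaborole (20 mol %, enantiomer giving the 7S,10S configuration), HN(SO2CF3)2 (18 mol %), CH2Cl2, −78 → −20 °C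
Reagents that add atoms: none
Why: The boron Lewis acid binds the formyl oxygen of 8 and a concerted, strongly asynchronous normal-demand [4+2] cycloaddition follows, in which C7 (largest HOMO coefficient, next to the silyloxy-bearing C6) bonds early to the β-carbon C8 and C9 then closes onto the fully substituted C10. The closest known reaction types are the thermal Diels–Alder reaction of 1-vinyl-2,6,6-trimethylcyclohexenes with acetylenic esters, the Lewis acid promoted Diels–Alder reaction of hindered 2-silyloxydienes that builds quaternary carbons, and the enantioselective Diels–Alder reaction of acetylenic aldehydes and ketones under chiral boron Lewis acids. One ring closes, ring B, by intermolecular suprafacial-suprafacial [4π+2π] addition onto preformed ring A, and it appears as a 1,4-cyclohexadiene (C5=C6 enol silane, C8=C9 enal) that cannot aromatise because C10 is quaternary. C10 is set by the catalyst, which screens one face of the bound ynal and so selects the diene face, and C7 is tied to C10 by the suprafacial course, since the two inside groups of the s-cis (Z)-diene (C20 methyl and H7) must end up cis, which is 7α-OAc with 10β-CH3. Regioselectivity is needed and is secured by the strong 6-silyloxy donor (formyl-bearing C9 para to C6) together with the two alkyl groups on C10, the 7-acetoxy group being too weak a donor to oppose them. Chemoselectivity for C≡C over C=O is needed as well and is helped by the bulky TBS group, whose slow transfer keeps any aldol-type addition reversible, while any (E)-isomer of 6 cannot reach the s-cis form and stays behind.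

Step 7
Reactants: 9 Diels–Alder adduct (11-aldehyde)
Product: 10 (7S,10R)-7α-acetoxy-6-(tert-butyldimethylsilyloxy)-13,14,15,16-tetranorlabda-5,8,11-triene (C9 vinyl)
Conditions: Ph3PCH3Br, KHMDS, THF, 0 °C; then 9, −78 → 0 °C
Reagents that add atoms: methyltriphenylphosphonium bromide, C[P+](c1ccccc1)(c1ccccc1)c1ccccc1.[Br-]
Why: Wittig methylenation, in which the unstabilised ylide adds to the aldehyde at low temperature far faster than it attacks the acetate or deprotonates C7, turns the activating formyl group into C11=C12 without touching a stereocentre.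

Step 8
Reactants: 7 but-2-yn-1-ol
Product: 11 (but-2-yn-1-yloxy)(tert-butyl)diphenylsilane
Conditions: TBDPSCl, imidazole, CH2Cl2, rt
Reagents that add atoms: tert-butyl(chloro)diphenylsilane, CC(C)(C)[Si](Cl)(c1ccccc1)c1ccccc1
Why: Standard silyl ether formation, TBDPS being chosen because it outlasts the aqueous acid of step 11 and later leaves with fluoride without harm to acetates.

Step 9
Reactants: 11 (but-2-yn-1-yloxy)(tert-butyl)diphenylsilane
Product: 13 (E)-tert-butyl[(3-iodobut-2-en-1-yl)oxy]diphenylsilane, via alkenylzirconocene 12 (not isolated)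
Conditions: Cp2Zr(H)Cl (slight excess), THF, rt → 40 °C; then I2, 0 °C
Reagents that add atoms: iodine, II
Why: Hydrozirconation adds Zr–H syn and equilibrates under a slight excess of Cp2Zr(H)Cl to the isomer with the metal next to the small methyl group, and iodinolysis with retention gives the (E)-iodide that encodes the C13=C14 geometry.

Step 10
Reactants: 10 C9-vinyl triene; 13 (E)-alkenyl iodide
Product: 15 (7S,10R,13E)-7α-acetoxy-6-(tert-butyldimethylsilyloxy)-15-(tert-butyldiphenylsilyloxy)labda-5,8,13-triene, via B-alkyl-9-BBN borane 14 (not isolated)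
Conditions: 9-borabicyclo[3.3.1]nonane (9-BBN-H), THF, rt; then 13, Pd(dppf)Cl2 (5 mol %), AsPh3, Cs2CO3, DMF/H2O, rt
Reagents that add atoms: none
Why: 9-BBN-H hydroborates only the monosubstituted C11=C12 alkene at C12 (both ring alkenes are tetrasubstituted) and the B-alkyl Suzuki–Miyaura coupling joins C12 to C13 with retention of the (E)-geometry, since zerovalent palladium inserts into the alkenyl iodide at room temperature much faster than it can ionise the hindered allylic acetate.

Step 11
Reactants: 15 enol silane with full side chain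
Product: 16 (5S,7S,10S,13E)-7α-acetoxy-15-(tert-butyldiphenylsilyloxy)labda-8,13-dien-6-one (trans-decalone)
Conditions: 1 M aq HCl, THF, 0 °C → rt, short contact
Reagents that add atoms: none
Why: In this acid hydrolysis of the enol silane C5 is protonated from the α face, anti to the axial C20 and 4β methyl groups, which gives the trans-fused (also thermodynamic) ketone, while the pseudoequatorial C7–H is poorly aligned with the carbonyl π system and resists enolisation and the TBDPS ether survives.

Step 12
Reactants: 16 7α-acetoxy-6-ketone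
Product: 17 (5S,6S,7S,10S,13E)-7α-acetoxy-15-(tert-butyldiphenylsilyloxy)labda-8,13-dien-6β-ol
Conditions: NaBH4, CeCl3·7H2O, MeOH/THF, −40 → 0 °C
Reagents that add atoms: none
Why: Borohydride reduction under Luche conditions follows steric approach control, because the β face of C6 is closed by the two syn-axial methyl groups (C20 and C19), so hydride arrives from the α face and gives the axial 6β-alcohol.

Step 13
Reactants: 17 6β-alcohol
Product: 18 (5S,6S,7S,10S,13E)-6β,7α-diacetoxy-15-(tert-butyldiphenylsilyloxy)labda-8,13-diene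
Conditions: Ac2O, 4-(dimethylamino)pyridine (DMAP), pyridine, 40 °C
Reagents that add atoms: acetic anhydride, CC(=O)OC(C)=O
Why: DMAP-catalysed acylation overcomes the hindrance of the axial 6β-hydroxyl, and any acetyl migration between O6 and O7 is without consequence because both end as acetates.

Step 14
Reactants: 18 diacetate silyl ether
Product: 19 6β,7α-diacetoxylabda-8,13E-dien-15-ol, (5S,6S,7S,10S), the target
Conditions: HF·pyridine, pyridine, THF, 0 °C → rt
Reagents that add atoms: none
Why: Fluoride-mediated desilylation in a pyridine-buffered medium cleaves only the Si–O bond and leaves both acetates, both alkenes and all four stereocentres untouched.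

**Compound list**
1 | β-cyclocitral | CC1=C(C=O)C(C)(C)CCC1 | starting material
2 | 2-[isopropoxy(dimethyl)silyl]-1-(2,6,6-trimethylcyclohex-1-en-1-yl)ethanol (racemic) | CC1=C(C(O)C[Si](C)(C)OC(C)C)C(C)(C)CCC1 | intermediate
3 | 1-(2,6,6-trimethylcyclohex-1-en-1-yl)ethane-1,2-diol (racemic) | CC1=C(C(O)CO)C(C)(C)CCC1 | intermediate
4 | 2-hydroxy-2-(2,6,6-trimethylcyclohex-1-en-1-yl)ethyl acetate (racemic) | CC(=O)OCC(O)C1=C(C)CCCC1(C)C | intermediate
5 | 2-oxo-2-(2,6,6-trimethylcyclohex-1-en-1-yl)ethyl acetate | CC(=O)OCC(=O)C1=C(C)CCCC1(C)C | intermediate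
6 | (Z)-2-(tert-butyldimethylsilyloxy)-2-(2,6,6-trimethylcyclohex-1-en-1-yl)ethenyl acetate | CC(=O)O/C=C(\O[Si](C)(C)C(C)(C)C)C1=C(C)CCCC1(C)C | intermediate
7 | but-2-yn-1-ol | CC#CCO | starting material
8 | but-2-ynal | CC#CC=O | intermediate
9 | (7S,10S)-7α-acetoxy-6-(TBSO)-12,13,14,15,16-pentanorlabda-5,8-dien-11-al | CC(=O)O[C@H]1C(C)=C(C=O)[C@@]2(C)CCCC(C)(C)C2=C1O[Si](C)(C)C(C)(C)C | intermediate
10 | (7S,10R)-7α-acetoxy-6-(TBSO)-13,14,15,16-tetranorlabda-5,8,11-triene | CC(=O)O[C@H]1C(C)=C(C=C)[C@@]2(C)CCCC(C)(C)C2=C1O[Si](C)(C)C(C)(C)C | intermediate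
11 | (but-2-yn-1-yloxy)(tert-butyl)diphenylsilane | CC#CCO[Si](c1ccccc1)(c1ccccc1)C(C)(C)C | intermediate
12 | (E)-[4-(TBDPSO)but-2-en-2-yl]zirconocene chloride | Cl[Zr](C1C=CC=C1)(C1C=CC=C1)/C(C)=C/CO[Si](c1ccccc1)(c1ccccc1)C(C)(C)C | intermediate
13 | (E)-tert-butyl[(3-iodobut-2-en-1-yl)oxy]diphenylsilane | I/C(C)=C/CO[Si](c1ccccc1)(c1ccccc1)C(C)(C)C | intermediate
14 | 12-(9-borabicyclo[3.3.1]nonan-9-yl) derivative of 11,12-dihydro-10 | CC(=O)O[C@H]1C(C)=C(CCB3C4CCCC3CCC4)[C@@]2(C)CCCC(C)(C)C2=C1O[Si](C)(C)C(C)(C)C | intermediate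
15 | (7S,10R,13E)-7α-acetoxy-6-(TBSO)-15-(TBDPSO)labda-5,8,13-triene | CC(=O)O[C@H]1C(C)=C(CC/C(C)=C/CO[Si](c3ccccc3)(c3ccccc3)C(C)(C)C)[C@@]2(C)CCCC(C)(C)C2=C1O[Si](C)(C)C(C)(C)C | intermediate
16 | (5S,7S,10S,13E)-7α-acetoxy-15-(TBDPSO)labda-8,13-dien-6-one | O=C1[C@@H](OC(C)=O)C(C)=C(CC/C(C)=C/CO[Si](c3ccccc3)(c3ccccc3)C(C)(C)C)[C@@]2(C)CCCC(C)(C)[C@H]12 | intermediate
17 | (5S,6S,7S,10S,13E)-7α-acetoxy-15-(TBDPSO)labda-8,13-dien-6β-ol | O[C@@H]1[C@@H](OC(C)=O)C(C)=C(CC/C(C)=C/CO[Si](c3ccccc3)(c3ccccc3)C(C)(C)C)[C@@]2(C)CCCC(C)(C)[C@H]12 | intermediate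
18 | (5S,6S,7S,10S,13E)-6β,7α-diacetoxy-15-(TBDPSO)labda-8,13-diene | CC(=O)O[C@@H]1[C@@H](OC(C)=O)C(C)=C(CC/C(C)=C/CO[Si](c3ccccc3)(c3ccccc3)C(C)(C)C)[C@@]2(C)CCCC(C)(C)[C@H]12 | intermediate
19 | 6β,7α-diacetoxylabda-8,13E-dien-15-ol | CC(=O)O[C@@H]1[C@@H](OC(C)=O)C(C)=C(CC/C(C)=C/CO)[C@@]2(C)CCCC(C)(C)[C@H]12 | target

Total step count: 14. Longest linear sequence: 11 steps (1, 2, 3, 4, 6, 7, 10, 11, 12, 13, 14).

**Steps most likely to fail**

1) Step 6.
- What may go wrong: the enol-silane terminus C7 may add to the activated formyl carbon (Mukaiyama aldol pathway) before the hindered diene reaches its s-cis form. The acid may strip the silyl group. The catalyst may tell the two diene faces apart poorly.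
- Fallback: it sets out from 6 and 8 and comes back at 9. The Lewis acid is left out. Diene and ynal are heated without catalyst (toluene, BHT, 110 °C, sealed tube) or pressed (CH2Cl2, 13 kbar, rt). Under these conditions a neutral ynal cannot enter the aldol pathway, and regiochemistry and the C7/C10 relation are still dictated by the diene. The product is then the racemate, that is 9 together with the mirror-image (7R,10R)-adduct F1. The two are separated by preparative chromatography on an amylose tris(3,5-dimethylphenylcarbamate) phase, and 9 goes on to step 7.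

2) Step 12.
- What may go wrong: facial selectivity may be poor because the pseudoaxial 7α-acetoxy group screens part of the α face. In the basic borohydride medium, enolisation of the β,γ-unsaturated α-acetoxy ketone may lead to epimerisation at C7 or drift of C8=C9 into conjugation.
- Fallback: it sets out from 15 and comes back at 18. The acetate is taken off while C6 is still masked: DIBAL-H (CH2Cl2, −78 °C) converts 15 into the 7α-alcohol enol silane F2. Then 1 M HCl in THF frees the 7α-hydroxy-6-ketone F3, which is reduced at once in acidic medium with Me4NBH(OAc)3 (MeCN/AcOH, −20 °C, Evans–Saksena reduction). Boron binds O7 on the α face and hands its hydride to C6 from that face, which should give the 6β,7α-diol F4. Double acetylation (Ac2O, DMAP, pyridine) leads to 18.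

3) Step 10.
- What may go wrong: transmetalation of the hindered borane may be slow, with protodeboronation. The aqueous carbonate may saponify the acetate. Zerovalent palladium may ionise the allylic acetate during a sluggish coupling.
- Fallback: it sets out from 10 and comes back at 15. Borane 14, made as before, is oxidised (NaBO3·4H2O, THF/H2O) to the primary 12-alcohol F5. An Appel reaction (I2, PPh3, imidazole, CH2Cl2) gives the 12-iodide F6. Zinc insertion (Zn dust, LiCl, THF, 40 °C) gives the alkylzinc iodide F7. A Negishi coupling with 13 (Pd(PPh3)4, THF, rt), free of base and water, gives 15.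

**Further compounds**
F1 | step 6 | (7R,10R)-7β-acetoxy-6-(TBSO)-12,13,14,15,16-pentanor-ent-labda-5,8-dien-11-al, mirror image of 9 | CC(=O)O[C@@H]1C(C)=C(C=O)[C@]2(C)CCCC(C)(C)C2=C1O[Si](C)(C)C(C)(C)C
F2 | step 12 | (7S,10R,13E)-6-(TBSO)-15-(TBDPSO)labda-5,8,13-trien-7α-ol | O[C@H]1C(C)=C(CC/C(C)=C/CO[Si](c3ccccc3)(c3ccccc3)C(C)(C)C)[C@@]2(C)CCCC(C)(C)C2=C1O[Si](C)(C)C(C)(C)C
F3 | step 12 | (5S,7S,10S,13E)-7α-hydroxy-15-(TBDPSO)labda-8,13-dien-6-one | O=C1[C@@H](O)C(C)=C(CC/C(C)=C/CO[Si](c3ccccc3)(c3ccccc3)C(C)(C)C)[C@@]2(C)CCCC(C)(C)[C@H]12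
F4 | step 12 | (5S,6S,7S,10S,13E)-15-(TBDPSO)labda-8,13-diene-6β,7α-diol | O[C@@H]1[C@@H](O)C(C)=C(CC/C(C)=C/CO[Si](c3ccccc3)(c3ccccc3)C(C)(C)C)[C@@]2(C)CCCC(C)(C)[C@H]12
F5 | step 10 | (7S,10R)-7α-acetoxy-6-(TBSO)-13,14,15,16-tetranorlabda-5,8-dien-12-ol | CC(=O)O[C@H]1C(C)=C(CCO)[C@@]2(C)CCCC(C)(C)C2=C1O[Si](C)(C)C(C)(C)C
F6 | step 10 | (7S,10R)-7α-acetoxy-12-iodo-6-(TBSO)-13,14,15,16-tetranorlabda-5,8-diene | CC(=O)O[C@H]1C(C)=C(CCI)[C@@]2(C)CCCC(C)(C)C2=C1O[Si](C)(C)C(C)(C)C
F7 | step 10 | 12-(iodozincio) analogue of F6 | CC(=O)O[C@H]1C(C)=C(CC[Zn]I)[C@@]2(C)CCCC(C)(C)C2=C1O[Si](C)(C)C(C)(C)C
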